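The north-east run is the very flask you are asked about, read up to 15.0 min, and the south-east run is an earlier one at other settings.

| flask | substrate | free enzyme | temperature | remark | time |
|---|---|---|---|---|---|
| north-east | 1 mM | 0.035 mol% | 37 °C | the very flask that is asked about, followed so far |  |
| south-east | 0.50 mM | 0.035 mol% | 43 °C | run made earlier |  |
| flask | 1.0 mM | 0.035 mol% | 37 °C |  | 20 min |

| run | time / min | target / % | substrate / % |
|---|---|---|---|
| north-east | 1.33 | 56.4 | 4.1 |
| north-east | 3.00 | 56.1 | 0 |
| north-east | 6.00 | 53.5 | 0 |
| north-east | 15.0 | 54.5 | 0 |
| south-east | 0.500 | 30.3 | 37.0 |
| south-east | 1.33 | 48.5 | 9.5 |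
| south-east | 2.50 | 52.2 | 2.9 |
| south-east | 4.00 | 53.3 | 2.5 |

(each reading ± 1 percentage point)

- target that was removed still counts
- additions bring no volume worth counting

- summer: at 20 min take out 90% of the target then present, then wait 40 min
- winter: at 20 min add free enzyme, 100% of the amount charged, then wait 40 min
- dawn: change nothing and wait 40 min more

1. target, in percent of the substrate first charged, at 20 min
2. the option that brings most further target ("none" if no option brings more than 2 percentage points) (summer / winter / dawn / none)
3. target present, with what was taken out counted in, in percent of the substrate first charged, after winter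
4. target present, with what was taken out counted in, in percent of the substrate first charged, after dawn

Fold the givens into one number. North-east substrate falls to 4.1% of the charge at 1.33 min; read as a pseudo-first-order decay, that is a lifetime of 0.416 min. Dividing 20 min by it gives 48.0: this is the lifetime number, the time of acting counted in substrate lifetimes. The fraction of the charge still there is e raised to minus that number, far less than the scatter of 1 percentage point. So I expect the flask to stand at its level, 54.7% as the mean of the readings from 3.00 min on, and I expect dawn and winter to add nothing, since they find no substrate to work on.

Is one number enough? No. It says when substrate has gone, but 45.3% of the charge is unread, and a flat target fits a stopped flask as well as a standing balance. Taking target out tests that balance, so I choose summer, without a size for its gain.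

The forecast gives 54.7% now, 54.5% after winter, 54.3% after dawn and, unlike my choice, none as best: “So my answer is none, with modest confidence”.

The flask gives 55.3% at 20 min, 55.3% after winter and 55.3% after dawn; summer is best, bringing 6.6 points, against 0 points for winter and 0 points for dawn.

    target + free enzyme ⇌ isomer of the product + free enzyme, rate k1*[free enzyme]*[target] forward; the back reaction follows from the equilibrium constant (K = 0.152, k = 3800 M⁻¹ s⁻¹, Ea = 34.0 kJ mol⁻¹, ΔH = −24.0 kJ mol⁻¹)
    2 substrate → self-condensation product (k = 17.8 M⁻¹ s⁻¹, Ea = 54.0 kJ mol⁻¹)
    substrate + free enzyme → target + free enzyme, rate k3*[substrate]*[free enzyme]/(1 + ([substrate]/Km3)) (2.07 mM, k = 97800 M⁻¹ s⁻¹, Ea = 12.0 kJ mol⁻¹)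
    free enzyme → unfolded enzyme (k = 1.20 × 10⁻⁴ s⁻¹, Ea = 233 kJ mol⁻¹)
    (constants at 37 °C)

While substrate lasted, its conversion into target and its self-condensation ran side by side, and at 2.00 min the flask held 1.04% substrate against 0.817% from the lifetime 0.416 min. Target and isomer of the product then exchanged with a relaxation half-life of 1.32 min, shorter than 20 min, and stood at 55.3% and 8.40% at that time. The lifetime number of 48.0 belongs to this flask and does not carry over unchanged to the neighbour charged with 2.5 mM at the same loading, which starts with more substrate; that neighbour holds 0% substrate at 20.0 min, with target at 50.6%.

(All runs are calculated with made-up constants; the scatter is artificial.)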